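**Plan**
- Retrosynthesis: ring C is cut at O1–C8a and C2–C3 in one stroke. This separates 4-(benzyloxy)benzaldehyde (O1=C2 with ring B) from an ortho-fluoroaryl α-benzyloxy ketone (C3–C4–C4a–C8a on ring A). Further cuts are C4–C4a (ortho-lithiation/acylation), the side-chain C=CH2 (hydrogenation) and the C6–C bond (aryllithium acylation).
- Enabling feature: C3 is α and C8a is ortho to the same C4 carbonyl. With fluorine on C8a, the unit F–C8a=C4a–C4(=O)–C3H2 is an arene-embedded Danishefsky-type diene, nucleophilic at C3 as its enol silane and electrophilic at C8a as a vinylogous acyl fluoride.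
- Forward order: ring A comes from 1-bromo-3,5-difluorobenzene, a symmetric arene, so no C6/C8 regiochemistry question arises. The side chain with its 4-oxyphenyl ring is attached next, then the ketone arm. Ring C is closed last and brings in ring B; global debenzylation ends the route.
- Stereochemistry: the benzylic (1R) centre comes from iridium-catalysed asymmetric hydrogenation of a 1,1-diarylethene. C2 (R) comes from an acyloxyborane-controlled aldol addition to the Si face of the aldehyde. C3 (R) comes from equilibration to the trans-diequatorial chromanone.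

Key step: step 8

Assumption: the tartaric acid enantiomer in step 8 is assigned by analogy with the usual models for this catalyst class; the antipode is equally available if the sense on these substrates proves opposite. In step 5 the ligand enantiomer that gives the (1R) centre is meant, both being equally available.

**Step 1**
Reactants: 1 1-bromo-3,5-difluorobenzene; 2 4-(benzyloxy)benzoyl chloride
Product: 4 [4-(benzyloxy)phenyl](4-bromo-2,6-difluorophenyl)methanone, via aryllithium 3 (not isolated)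
Conditions: LiN(i-Pr)2, THF, −78 °C; then cannulated into 2, THF, −78 °C
Reagents that add atoms: none
Why: Deprotonation occurs at the C–H flanked by both fluorines (directed ortho-metalation), and acylation of the hindered aryllithium by the acid chloride at −78 °C should stop at the diaryl ketone.

**Step 2**
Reactants: 4 [4-(benzyloxy)phenyl](4-bromo-2,6-difluorophenyl)methanone
Product: 5 [2,6-bis(benzyloxy)-4-bromophenyl][4-(benzyloxy)phenyl]methanone
Conditions: BnOH (2.3 equiv), NaH (2.3 equiv), DMF, 0 to 60 °C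
Reagents that add atoms: benzyl alcohol, OCc1ccccc1
Why: Twofold SNAr by benzyloxide at the two fluorines ortho to the ketone, with the para bromide kept as the much poorer nucleofuge, fixes the oxygen pattern of ring A without any regiochemical choice.

**Step 3**
Reactants: 5 [2,6-bis(benzyloxy)-4-bromophenyl][4-(benzyloxy)phenyl]methanone
Product: 6 [2,6-bis(benzyloxy)-4-fluorophenyl][4-(benzyloxy)phenyl]methanone
Conditions: (cod)Pd(CH2SiMe3)2 (4 mol %), AlPhos (6 mol %), AgF (2 equiv), KF (0.5 equiv), cyclohexane, 90 °C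
Reagents that add atoms: silver fluoride, [Ag+].[F-]
Why: Palladium-catalysed nucleophilic fluorination of an aryl bromide (Buchwald type) should work here because the bromide is para to an acyl group and the ketone is not enolisable.

**Step 4**
Reactants: 6 [2,6-bis(benzyloxy)-4-fluorophenyl][4-(benzyloxy)phenyl]methanone
Product: 8 1,3-bis(benzyloxy)-2-{1-[4-(benzyloxy)phenyl]ethenyl}-5-fluorobenzene, via tertiary carbinol 7 (not isolated)
Conditions: MeMgBr, THF, 0 °C to rt; 1 M HCl work-up; then TsOH·H2O (5 mol %), toluene, 40 °C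
Reagents that add atoms: methylmagnesium bromide, C[Mg]Br
Why: Grignard addition to the non-enolisable diaryl ketone and acid-catalysed E1 dehydration through the doubly benzylic cation can give only the exocyclic 1,1-diarylethene.

**Step 5**
Reactants: 8 1,3-bis(benzyloxy)-2-{1-[4-(benzyloxy)phenyl]ethenyl}-5-fluorobenzene
Product: 9 1,3-bis(benzyloxy)-2-{(1R)-1-[4-(benzyloxy)phenyl]ethyl}-5-fluorobenzene
Conditions: [Ir(cod)(L)]B[3,5-(CF3)2C6H3]4 (2 mol %; L = ThrePHOX, using the enantiomer that gives (1R)-9), H2 (50 bar), CH2Cl2, rt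
Reagents that add atoms: none
Why: Iridium N,P-ligand asymmetric hydrogenation of a 1,1-diarylethene should deliver hydrogen to the face that gives the (1R) centre, because the twisted 2,6-dialkoxyaryl group and the coplanar para-substituted aryl group are sterically very different.

**Step 6**
Reactants: 9 1,3-bis(benzyloxy)-2-{(1R)-1-[4-(benzyloxy)phenyl]ethyl}-5-fluorobenzene; 10 2-(benzyloxy)-N-methoxy-N-methylacetamide
Product: 12 2-(benzyloxy)-1-{2,4-bis(benzyloxy)-3-[(1R)-1-[4-(benzyloxy)phenyl]ethyl]-6-fluorophenyl}ethan-1-one, via aryllithium 11 (not isolated)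
Conditions: n-BuLi, THF, −78 °C; then 10, −78 to −40 °C; 1 M HCl
Reagents that add atoms: none
Why: Directed ortho-metalation at the C–H flanked by fluorine and benzyloxy (the two such positions are homotopic), followed by Weinreb ketone synthesis, places the acyl arm next to fluorine; the hindered diarylmethine C–H should not be removed at −78 °C.

**Step 7**
Reactants: 12 2-(benzyloxy)-1-{2,4-bis(benzyloxy)-3-[(1R)-1-[4-(benzyloxy)phenyl]ethyl]-6-fluorophenyl}ethan-1-one
Product: 13 {[(1Z)-2-(benzyloxy)-1-{2,4-bis(benzyloxy)-3-[(1R)-1-[4-(benzyloxy)phenyl]ethyl]-6-fluorophenyl}ethenyl]oxy}trimethylsilane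
Conditions: Me3SiOTf, Et3N, CH2Cl2, 0 °C; pentane extraction
Reagents that add atoms: trimethylsilyl trifluoromethanesulfonate, C[Si](C)(C)OS(=O)(=O)C(F)(F)F
Why: Soft enolisation with O-silylation should give mainly the (Z)-enol silane, and the geometry is not critical because the next step is stereoconvergent.

**Step 8**
Reactants: 13 {[(1Z)-2-(benzyloxy)-1-{2,4-bis(benzyloxy)-3-[(1R)-1-[4-(benzyloxy)phenyl]ethyl]-6-fluorophenyl}ethenyl]oxy}trimethylsilane; 14 4-(benzyloxy)benzaldehyde
Product: 17 (2R,3R)-3,5,7-tris(benzyloxy)-2-[4-(benzyloxy)phenyl]-6-{(1R)-1-[4-(benzyloxy)phenyl]ethyl}-2,3-dihydro-4H-chromen-4-one, via silyl aldol 15 (not isolated), via cis-chromanone 16 (not isolated)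
Conditions: acyloxyborane from (2S,3S)-2-O-(2,6-diisopropoxybenzoyl)tartaric acid and BH3·THF (20 mol %), EtCN, −78 °C; then Bu4N[Ph3SiF2] (0.5 equiv), THF, −78 to −20 °C; AcOH; then Et3N–AcOH (1:1), MeOH–THF, 40 °C
Reagents that add atoms: none
Why: Proposed new method: the boron-bound aldehyde 14 is attacked on its Si face by the enol silane carbon C3 through an open Mukaiyama transition state and silyl transfer gives the O-silyl aldol 15, which cannot revert; catalytic fluoride then unmasks the C2 alkoxide, O1 adds to C8a of the vinylogous acyl fluoride F–C8a=C4a–C4=O (Meisenheimer adduct stabilised by the C4 carbonyl), and the expelled fluoride is taken up by the silicon of the next molecule, so the ring closure is a net-neutral fluoride relay that ends in Me3SiF. The closest known reaction types are the chiral acyloxyborane-catalysed Mukaiyama aldol of aryl ketone enol silanes with aromatic aldehydes, the fluoride-catalysed desilylative SNAr etherification of acyl-activated aryl fluorides and, as a stepwise relative, the Danishefsky hetero-Diels–Alder synthesis of dihydropyranones. Ring C closes by a 6-endo-trig addition–elimination at C8a with retention at C2, since the C2–O1 bond is never broken. C2 (R) is set by the catalyst in the aldol step, whereas C3 is formed mainly syn (cis-chromanone 16) and is then equilibrated to the trans (2R,3R) isomer with both substituents equatorial, in an amine–ammonium buffer whose high proton supply should let reprotonation of the enolate outrun β-elimination of O1. The step needs ring closure to be faster than retro-aldol cleavage of the transient alkoxide and needs O1 to attack only C8a; the first is served by keeping the alkoxide at chain-carrier concentration with a non-chelating cation at low temperature, the second by C8a being the only carbon of ring A that carries a leaving group.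

**Step 9**
Reactants: 17 (2R,3R)-3,5,7-tris(benzyloxy)-2-[4-(benzyloxy)phenyl]-6-{(1R)-1-[4-(benzyloxy)phenyl]ethyl}-2,3-dihydro-4H-chromen-4-one
Product: 18 (2R,3R)-3,5,7-trihydroxy-2-(4-hydroxyphenyl)-6-[(1R)-1-(4-hydroxyphenyl)ethyl]-2,3-dihydro-4H-chromen-4-one
Conditions: H2 (1 atm), Pd(OH)2/C, EtOAc–MeOH, rt, stopped at five equivalents of uptake
Reagents that add atoms: none
Why: Hydrogenolysis of the five benzyl ethers under neutral conditions should leave the aryl ketone, the C2–O1 bond (an aryl ether conjugated with C4=O) and the three stereocentres untouched.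

**Compound list**
1 | 1-bromo-3,5-difluorobenzene | Fc1cc(F)cc(Br)c1 | starting material
2 | 4-(benzyloxy)benzoyl chloride | O=C(Cl)c1ccc(OCc2ccccc2)cc1 | starting material
3 | (4-bromo-2,6-difluorophenyl)lithium | [Li]c1c(F)cc(Br)cc1F | intermediate
4 | [4-(benzyloxy)phenyl](4-bromo-2,6-difluorophenyl)methanone | O=C(c1ccc(OCc2ccccc2)cc1)c1c(F)cc(Br)cc1F | intermediate
5 | [2,6-bis(benzyloxy)-4-bromophenyl][4-(benzyloxy)phenyl]methanone | O=C(c1ccc(OCc2ccccc2)cc1)c1c(OCc2ccccc2)cc(Br)cc1OCc1ccccc1 | intermediate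
6 | [2,6-bis(benzyloxy)-4-fluorophenyl][4-(benzyloxy)phenyl]methanone | O=C(c1ccc(OCc2ccccc2)cc1)c1c(OCc2ccccc2)cc(F)cc1OCc1ccccc1 | intermediate
7 | 1-[2,6-bis(benzyloxy)-4-fluorophenyl]-1-[4-(benzyloxy)phenyl]ethan-1-ol (racemic) | CC(O)(c1ccc(OCc2ccccc2)cc1)c1c(OCc2ccccc2)cc(F)cc1OCc1ccccc1 | intermediate
8 | 1,3-bis(benzyloxy)-2-{1-[4-(benzyloxy)phenyl]ethenyl}-5-fluorobenzene | C=C(c1ccc(OCc2ccccc2)cc1)c1c(OCc2ccccc2)cc(F)cc1OCc1ccccc1 | intermediate
9 | 1,3-bis(benzyloxy)-2-{(1R)-1-[4-(benzyloxy)phenyl]ethyl}-5-fluorobenzene | C[C@H](c1ccc(OCc2ccccc2)cc1)c1c(OCc2ccccc2)cc(F)cc1OCc1ccccc1 | intermediate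
10 | 2-(benzyloxy)-N-methoxy-N-methylacetamide | CON(C)C(=O)COCc1ccccc1 | starting material
11 | {2,4-bis(benzyloxy)-3-[(1R)-1-[4-(benzyloxy)phenyl]ethyl]-6-fluorophenyl}lithium | C[C@H](c1ccc(OCc2ccccc2)cc1)c1c(OCc2ccccc2)cc(F)c([Li])c1OCc1ccccc1 | intermediate
12 | 2-(benzyloxy)-1-{2,4-bis(benzyloxy)-3-[(1R)-1-[4-(benzyloxy)phenyl]ethyl]-6-fluorophenyl}ethan-1-one | C[C@H](c1ccc(OCc2ccccc2)cc1)c1c(OCc2ccccc2)cc(F)c(C(=O)COCc2ccccc2)c1OCc1ccccc1 | intermediate
13 | {[(1Z)-2-(benzyloxy)-1-{2,4-bis(benzyloxy)-3-[(1R)-1-[4-(benzyloxy)phenyl]ethyl]-6-fluorophenyl}ethenyl]oxy}trimethylsilane | C[C@H](c1ccc(OCc2ccccc2)cc1)c1c(OCc2ccccc2)cc(F)c(/C(O[Si](C)(C)C)=C/OCc2ccccc2)c1OCc1ccccc1 | intermediate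
14 | 4-(benzyloxy)benzaldehyde | O=Cc1ccc(OCc2ccccc2)cc1 | starting material
15 | (2S,3R)-2-(benzyloxy)-1-{2,4-bis(benzyloxy)-3-[(1R)-1-[4-(benzyloxy)phenyl]ethyl]-6-fluorophenyl}-3-[4-(benzyloxy)phenyl]-3-[(trimethylsilyl)oxy]propan-1-one | C[C@H](c1ccc(OCc2ccccc2)cc1)c1c(OCc2ccccc2)cc(F)c(C(=O)[C@@H](OCc2ccccc2)[C@@H](c2ccc(OCc3ccccc3)cc2)O[Si](C)(C)C)c1OCc1ccccc1 | intermediate
16 | (2R,3S)-3,5,7-tris(benzyloxy)-2-[4-(benzyloxy)phenyl]-6-{(1R)-1-[4-(benzyloxy)phenyl]ethyl}-2,3-dihydro-4H-chromen-4-one (cis) | C[C@H](c1ccc(OCc2ccccc2)cc1)c1c(OCc2ccccc2)cc2c(c1OCc1ccccc1)C(=O)[C@@H](OCc1ccccc1)[C@@H](c1ccc(OCc3ccccc3)cc1)O2 | intermediate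
17 | (2R,3R)-3,5,7-tris(benzyloxy)-2-[4-(benzyloxy)phenyl]-6-{(1R)-1-[4-(benzyloxy)phenyl]ethyl}-2,3-dihydro-4H-chromen-4-one (trans) | C[C@H](c1ccc(OCc2ccccc2)cc1)c1c(OCc2ccccc2)cc2c(c1OCc1ccccc1)C(=O)[C@H](OCc1ccccc1)[C@@H](c1ccc(OCc3ccccc3)cc1)O2 | intermediate
18 | (2R,3R)-3,5,7-trihydroxy-2-(4-hydroxyphenyl)-6-[(1R)-1-(4-hydroxyphenyl)ethyl]-2,3-dihydro-4H-chromen-4-one | C[C@H](c1ccc(O)cc1)c1c(O)cc2c(c1O)C(=O)[C@H](O)[C@@H](c1ccc(O)cc1)O2 | target

**Totals and risks**
Total step count: 9. Longest linear sequence: 9 steps (1 to 18).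

Steps most likely to fail:

Step 8. The transient C2 alkoxide may undergo retro-aldol cleavage before it closes the ring. The finished chromanone may also be enolised and opened by β-elimination of O1. Either process erodes the configuration at C2, and equilibration at C3 may stop short of the trans isomer. The fallback closes ring C at O1–C2 under non-basic conditions instead. It sets out from 12: SNAr exchange of fluoride for hydroxide (acetohydroxamic acid, K2CO3, DMSO, 80 °C) should give the ortho-hydroxy ketone 2-(benzyloxy)-1-{2,4-bis(benzyloxy)-3-[(1R)-1-[4-(benzyloxy)phenyl]ethyl]-6-hydroxyphenyl}ethan-1-one F1. Twofold silylation (Me3SiOTf, Et3N) gives the aryl silyl ether enol silane F2. Mukaiyama aldol addition to 14 under the acyloxyborane from (2R,3R)-tartaric acid (Re-face attack), with acidic work-up, gives the syn aldol with free phenol F3. Mitsunobu cyclisation (PPh3, DIAD, THF, 0 °C), in which the phenol oxygen displaces the activated carbinol with inversion at C2, gives the trans compound directly and comes back to the route at 17.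

Step 5. Face discrimination on the hindered diarylethene may be insufficient, or hydrogen uptake slow. The fallback sets the centre by a stereospecific substitution and sets out from 6. Asymmetric transfer hydrogenation (RuCl(TsDPEN)(p-cymene), HCO2H–Et3N, the catalyst enantiomer being chosen for the (S)-carbinol) gives the (S)-diarylmethanol F4. O-Alkylation (NaH, BrCH2CH2OMe) gives the (S)-2-methoxyethyl ether F5. Nickel-catalysed Kumada coupling with MeMgI (Ni(cod)2, DPEphos, toluene, rt), which proceeds with inversion, comes back to the route at 9.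

Step 3. Hydrodebromination may compete, or C–F reductive elimination at palladium may be too slow. The fallback forms the C–F bond oxidatively at copper through a boronate and sets out from 5. Miyaura borylation (B2pin2, PdCl2(dppf), KOAc, dioxane, 80 °C) gives the aryl pinacol boronate F6. Copper-mediated fluorination (Cu(OTf)2, KF, MeCN, 60 °C) comes back to the route at 6.

**Further compounds**
F1 | step 8 | 2-(benzyloxy)-1-{2,4-bis(benzyloxy)-3-[(1R)-1-[4-(benzyloxy)phenyl]ethyl]-6-hydroxyphenyl}ethan-1-one | C[C@H](c1ccc(OCc2ccccc2)cc1)c1c(OCc2ccccc2)cc(O)c(C(=O)COCc2ccccc2)c1OCc1ccccc1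
F2 | step 8 | {[(1Z)-2-(benzyloxy)-1-{2,4-bis(benzyloxy)-3-[(1R)-1-[4-(benzyloxy)phenyl]ethyl]-6-[(trimethylsilyl)oxy]phenyl}ethenyl]oxy}trimethylsilane | C[C@H](c1ccc(OCc2ccccc2)cc1)c1c(OCc2ccccc2)cc(O[Si](C)(C)C)c(/C(O[Si](C)(C)C)=C/OCc2ccccc2)c1OCc1ccccc1
F3 | step 8 | (2R,3S)-2-(benzyloxy)-1-{2,4-bis(benzyloxy)-3-[(1R)-1-[4-(benzyloxy)phenyl]ethyl]-6-hydroxyphenyl}-3-[4-(benzyloxy)phenyl]-3-hydroxypropan-1-one | C[C@H](c1ccc(OCc2ccccc2)cc1)c1c(OCc2ccccc2)cc(O)c(C(=O)[C@H](OCc2ccccc2)[C@@H](O)c2ccc(OCc3ccccc3)cc2)c1OCc1ccccc1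
F4 | step 5 | (S)-[2,6-bis(benzyloxy)-4-fluorophenyl][4-(benzyloxy)phenyl]methanol | O[C@@H](c1ccc(OCc2ccccc2)cc1)c1c(OCc2ccccc2)cc(F)cc1OCc1ccccc1
F5 | step 5 | 1,3-bis(benzyloxy)-2-{(S)-[4-(benzyloxy)phenyl](2-methoxyethoxy)methyl}-5-fluorobenzene | COCCO[C@@H](c1ccc(OCc2ccccc2)cc1)c1c(OCc2ccccc2)cc(F)cc1OCc1ccccc1
F6 | step 3 | [2,6-bis(benzyloxy)-4-(4,4,5,5-tetramethyl-1,3,2-dioxaborolan-2-yl)phenyl][4-(benzyloxy)phenyl]methanone | O=C(c1ccc(OCc2ccccc2)cc1)c1c(OCc2ccccc2)cc(B2OC(C)(C)C(C)(C)O2)cc1OCc1ccccc1
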